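**Strategy**

- Retrosynthesis: with the free phenol masked as a benzyl ether, the pyran-4-one ring is cut at C4a–C4, C4–C3 and O1–C2. This gives 2-iodo-4,5-dimethoxyphenol (O1, C8a, C4a), carbon monoxide (C4) and a terminal 4-arylbut-1-yne (C3, C2 and both CH2 groups).
- Enabling feature: C4 is a carbonyl carbon lying between aryl carbon C4a and the vinylic CH at C3, and C2 holds the only bond (the CH2CH2 tether) to the 3-hydroxy-4-methoxyphenyl ring.
- The alkyne is cut at its ArCH2–CH2 bond into an isovanillin-derived benzyl bromide and the propargyl anion of 1-(trimethylsilyl)propyne.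
- Forward: the butynyl chain is built on the isovanillin ring (steps 1 to 5) and 3,4-dimethoxyphenol is iodinated (step 6). The three components are then joined with closure of the pyranone, the only ring that is made (step 7), and hydrogenolysis frees the phenol (step 8).
- Stereochemistry: the target has no stereocentre and no stereogenic double bond, so nothing is set or carried.

Key step: step 7

Remark: the enaminone that forms in the key step is a push-pull alkene of no fixed geometry and is written without alkene configuration.

**Route**

Step 1
Reactants: 1 isovanillin (3-hydroxy-4-methoxybenzaldehyde); 2 benzyl bromide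
Product: 3 3-(benzyloxy)-4-methoxybenzaldehyde
Conditions: K2CO3, DMF, 60 °C
Reagents that add atoms: none
Why: Williamson ether synthesis, in which the phenoxide of 1 (its only acidic site) displaces bromide from 2 by SN2 while the aldehyde is inert to carbonate.

Step 2
Reactants: 3 3-(benzyloxy)-4-methoxybenzaldehyde
Product: 4 [3-(benzyloxy)-4-methoxyphenyl]methanol
Conditions: NaBH4, MeOH, 0 °C to rt
Reagents that add atoms: none
Why: Borohydride reduction of an aromatic aldehyde to the primary benzylic alcohol is chemoselective and leaves the benzyl and methyl ethers untouched.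

Step 3
Reactants: 4 [3-(benzyloxy)-4-methoxyphenyl]methanol
Product: 5 2-(benzyloxy)-4-(bromomethyl)-1-methoxybenzene
Conditions: PBr3, CH2Cl2, 0 °C
Reagents that add atoms: phosphorus tribromide, BrP(Br)Br
Why: Bromination of a benzylic alcohol with PBr3 proceeds through a phosphite ester that bromide displaces by SN2; at 0 °C the aryl ethers should not be cleaved, and the reactive bromide is used at once.

Step 4
Reactants: 5 2-(benzyloxy)-4-(bromomethyl)-1-methoxybenzene; 6 1-(trimethylsilyl)propyne
Product: 8 {4-[3-(benzyloxy)-4-methoxyphenyl]but-1-yn-1-yl}trimethylsilane, via 3-(trimethylsilyl)prop-2-ynyllithium 7 (not isolated)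
Conditions: 6, n-BuLi, THF, −78 °C; then 5, −78 °C to rt
Reagents that add atoms: none
Why: Propargylic lithiation of 6 gives the silyl-stabilised anion 7, and its SN2 alkylation by the primary benzylic bromide should occur at the CH2 terminus because the bulky silyl group disfavours reaction through the allenyl end (alkylation of lithiated 1-(trimethylsilyl)propyne).

Step 5
Reactants: 8 {4-[3-(benzyloxy)-4-methoxyphenyl]but-1-yn-1-yl}trimethylsilane
Product: 9 2-(benzyloxy)-4-(but-3-yn-1-yl)-1-methoxybenzene
Conditions: K2CO3 (cat.), MeOH, rt
Reagents that add atoms: none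
Why: Methoxide-mediated protodesilylation of an alkynylsilane cleaves only the C(sp)–Si bond and is mild enough to leave both ether types intact.

Step 6
Reactants: 10 3,4-dimethoxyphenol
Product: 11 2-iodo-4,5-dimethoxyphenol
Conditions: I2, AgO2CCF3, CHCl3, 0 °C to rt
Reagents that add atoms: iodine, II
Why: Silver-assisted electrophilic aromatic iodination of an activated phenol should go to the open position ortho to OH and para to the 3-methoxy group, because the other ortho position is crowded between OH and OMe and the para position is occupied.

Step 7
Reactants: 11 2-iodo-4,5-dimethoxyphenol; 9 2-(benzyloxy)-4-(but-3-yn-1-yl)-1-methoxybenzene; 12 carbon monoxide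
Product: 15 2-{2-[3-(benzyloxy)-4-methoxyphenyl]ethyl}-6,7-dimethoxy-4H-chromen-4-one, via o-hydroxyaryl ynone 13 (not isolated), via β-diethylamino enone 14 (not isolated)
Conditions: PdCl2(dppf) (cat.), CO (20 atm), Et2NH, 120 °C
Reagents that add atoms: none
Why: Zerovalent palladium generated from PdCl2(dppf) inserts into the C–I bond of 11, CO insertion gives an aroylpalladium iodide, and alkynylation by 9 followed by reductive elimination delivers ynone 13, forming the C4a–C4 and C4–C3 bonds. Diethylamine then adds to the ynone to give the β-amino enone 14, and the ortho phenol oxygen attacks the amine-bearing carbon (C2) and expels diethylamine, forming O1–C2. The closest known reaction type is the palladium-catalysed carbonylative Sonogashira annulation of o-iodophenols with terminal alkynes in secondary amines, which gives 2-substituted chromones, 2-alkyl ones included. The pyran-4-one ring is closed in a 6-endo addition–elimination, and no stereocentre is created. The step needs six-membered closure instead of 5-exo closure to an aurone, and carbonylative instead of direct coupling (which would end in a benzofuran): the enaminone leaves only C2 electrophilic, and CO pressure without copper favours acyl transfer. In the substrates, the free OH ortho to iodine in 11 is placed for the closure and the benzyl ether of 9 keeps the second phenol out of competing aryloxycarbonylation.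

Step 8
Reactants: 15 2-{2-[3-(benzyloxy)-4-methoxyphenyl]ethyl}-6,7-dimethoxy-4H-chromen-4-one
Product: 16 2-[2-(3-hydroxy-4-methoxyphenyl)ethyl]-6,7-dimethoxy-4H-chromen-4-one
Conditions: H2 (1 atm), 10% Pd/C, EtOAc, rt, stopped when 15 is consumed
Reagents that add atoms: none
Why: Catalytic hydrogenolysis of an aryl benzyl ether should be much faster than hydrogenation of the vinylogous-ester C2–C3 bond of the chromone, and the three methyl ethers are inert.

**Compound list**

1 | isovanillin (3-hydroxy-4-methoxybenzaldehyde) | COc1ccc(C=O)cc1O | starting material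
2 | benzyl bromide | BrCc1ccccc1 | starting material
3 | 3-(benzyloxy)-4-methoxybenzaldehyde | COc1ccc(C=O)cc1OCc1ccccc1 | intermediate
4 | [3-(benzyloxy)-4-methoxyphenyl]methanol | COc1ccc(CO)cc1OCc1ccccc1 | intermediate
5 | 2-(benzyloxy)-4-(bromomethyl)-1-methoxybenzene | COc1ccc(CBr)cc1OCc1ccccc1 | intermediate
6 | 1-(trimethylsilyl)propyne | CC#C[Si](C)(C)C | starting material
7 | 3-(trimethylsilyl)prop-2-ynyllithium (not isolated) | [Li]CC#C[Si](C)(C)C | intermediate
8 | {4-[3-(benzyloxy)-4-methoxyphenyl]but-1-yn-1-yl}trimethylsilane | COc1ccc(CCC#C[Si](C)(C)C)cc1OCc1ccccc1 | intermediate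
9 | 2-(benzyloxy)-4-(but-3-yn-1-yl)-1-methoxybenzene | COc1ccc(CCC#C)cc1OCc1ccccc1 | intermediate
10 | 3,4-dimethoxyphenol | COc1ccc(O)cc1OC | starting material
11 | 2-iodo-4,5-dimethoxyphenol | COc1cc(O)c(I)cc1OC | intermediate
12 | carbon monoxide | [C-]#[O+] | starting material
13 | 5-[3-(benzyloxy)-4-methoxyphenyl]-1-(2-hydroxy-4,5-dimethoxyphenyl)pent-2-yn-1-one (not isolated) | COc1ccc(CCC#CC(=O)c2cc(OC)c(OC)cc2O)cc1OCc1ccccc1 | intermediate
14 | 5-[3-(benzyloxy)-4-methoxyphenyl]-3-(diethylamino)-1-(2-hydroxy-4,5-dimethoxyphenyl)pent-2-en-1-one (not isolated, alkene geometry not fixed) | CCN(CC)C(CCc1ccc(OC)c(OCc2ccccc2)c1)=CC(=O)c1cc(OC)c(OC)cc1O | intermediate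
15 | 2-{2-[3-(benzyloxy)-4-methoxyphenyl]ethyl}-6,7-dimethoxy-4H-chromen-4-one | COc1ccc(CCc2cc(=O)c3cc(OC)c(OC)cc3o2)cc1OCc1ccccc1 | intermediate
16 | 2-[2-(3-hydroxy-4-methoxyphenyl)ethyl]-6,7-dimethoxy-4H-chromen-4-one | COc1ccc(CCc2cc(=O)c3cc(OC)c(OC)cc3o2)cc1O | target

**Step count**

Total: 8 steps. Longest linear sequence: 7 steps (steps 1, 2, 3, 4, 5, 7, 8 from isovanillin); step 6 is the one-step side branch.

**Steps most likely to fail**

1. Step 7. Oxidative addition into the electron-rich C–I bond may be slow. Direct alkynylation without CO uptake (followed by cyclisation to a benzofuran), or capture of the aroylpalladium by diethylamine, could then outrun ynone formation. The fallback is palladium-free and sets out from alkyne 9. Deprotonation with n-BuLi (THF, −78 °C) should give the lithium acetylide {4-[3-(benzyloxy)-4-methoxyphenyl]but-1-yn-1-yl}lithium F1. This is added to commercial 2-hydroxy-4,5-dimethoxybenzaldehyde, whose phenol has first been turned into its lithium salt with one equivalent of LiN(SiMe3)2. The product should be the propargylic alcohol 5-[3-(benzyloxy)-4-methoxyphenyl]-1-(2-hydroxy-4,5-dimethoxyphenyl)pent-2-yn-1-ol F2 (racemic; the carbinol centre disappears in the next operation). Oxidation with MnO2 in CH2Cl2 at rt should give ynone 13, now isolated, where the fallback comes back to the route. Warming 13 in Et2NH/EtOH should then carry it through 14 to chromone 15.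

2. Step 4. Lithium–bromine exchange or electron transfer at the electron-rich benzylic bromide may cause homocoupling, or the ambident anion may react through its allenyl terminus. The fallback sets out from aldehyde 3. Zinc-mediated Barbier propargylation (propargyl bromide, Zn dust, THF/saturated aqueous NH4Cl, 0 °C to rt) should give the homopropargylic alcohol 1-[3-(benzyloxy)-4-methoxyphenyl]but-3-yn-1-ol F3 (racemic). Ionic deoxygenation of this para-methoxy-stabilised benzylic alcohol with Et3SiH and CF3CO2H in CH2Cl2 at −20 to 0 °C should then give alkyne 9. The fallback thus leaves the route at 3 and comes back at 9, bypassing steps 2 to 5.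

3. Step 8. Hydrogen may add to the C2–C3 double bond of the pyranone while the benzyl ether is being cleaved, giving a chromanone. The fallback sets out from 15 and replaces the reductive cleavage by a Lewis acid one with no hydrogen source present. BCl3 with pentamethylbenzene as benzyl cation scavenger in CH2Cl2 at −78 °C should ionise only the benzylic C–O bond and leave the methyl ethers and the enone alone. It comes back to the route at target 16 and makes no new compound.

**Further compounds**

F1 | step 7 | {4-[3-(benzyloxy)-4-methoxyphenyl]but-1-yn-1-yl}lithium | [Li]C#CCCc1ccc(OC)c(OCc2ccccc2)c1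
F2 | step 7 | 5-[3-(benzyloxy)-4-methoxyphenyl]-1-(2-hydroxy-4,5-dimethoxyphenyl)pent-2-yn-1-ol (racemic) | COc1ccc(CCC#CC(O)c2cc(OC)c(OC)cc2O)cc1OCc1ccccc1
F3 | step 4 | 1-[3-(benzyloxy)-4-methoxyphenyl]but-3-yn-1-ol (racemic) | COc1ccc(C(O)CC#C)cc1OCc1ccccc1
F0 | step 8 | none | none
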